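The meeting took up the flask.

| setting | summer | dawn | noon | flask |
|---|---|---|---|---|
| starting material | 0.050 M | 0.050 M | 0.10 M | 0.050 M |
| reagent | 0.055 M | 0.055 M | 0.055 M | 0.0550 M |
| second substrate | 0.025 M (fed, over 40 h) | 0.025 M (fed, over 40 h) | 0.025 M (fed, over 40 h) | 0.0250 M (fed, over 40 h) |
| third substrate | 0.12 M | 0.19 M | 0.25 M | 0.250 M |
| remark | run made earlier | run made earlier | run made earlier |  |
| time |  |  |  | 5.0 d |

| run | time / d | target / % | starting material / % |
|---|---|---|---|
| summer | 0.104 | 50.3 | 49.1 |
| summer | 0.250 | 65.3 | 32.5 |
| summer | 0.625 | 68.5 | 25.1 |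
| summer | 2.08 | 58.5 | 24.4 |
| summer | 5.00 | 42.3 | 23.9 |
| dawn | 0.104 | 48.6 | 51.2 |
| dawn | 0.250 | 60.3 | 38.3 |
| dawn | 0.625 | 62.7 | 33.1 |
| dawn | 2.08 | 51.1 | 32.0 |
| dawn | 5.00 | 38.0 | 32.8 |
| noon | 0.104 | 36.6 | 63.2 |
| noon | 0.250 | 39.3 | 58.8 |
| noon | 0.625 | 37.9 | 59.4 |
| noon | 2.08 | 32.3 | 58.8 |
| noon | 5.00 | 22.8 | 58.3 |

(scatter of a reading: 0.5 percentage points)

- the numbers in the tables scatter by 0.5 percentage points (one standard deviation)
- steps that have been proposed: second substrate + reagent -> second product; third substrate + reagent -> third product; starting material + reagent -> target; target <-> isomer of the product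

1. time up to 5.0 d at which target stands highest
2. the amount of target, in percent of the starting material charged, at that time

The kineticist reported that late in the earlier runs starting material stood still, at 23.9% in summer, 32.8% in dawn and 58.3% in noon. She read this as the end of the reagent, the limiting reagent, of which 0.055 M was charged. If starting material and third substrate compete for it, then s = c^a, where s and c are the fractions of each left. She took c from the reagent balance, setting second substrate aside as a premise, and the readings gave 9.40, 9.33 and 9.87. The mean, 9.53, is the selectivity factor a, the ratio of the two logarithms ln(1/s) and ln(1/c).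

The secretary's own reckoning tried dawn's s on the flask, and balance and rule returned 42.6%. The mean of the two, 37.7%, returned 38.4%. Dawn's target reading at 0.625 d was 93.7% of the converted material, so the secretary expected a peak near 57.7%, between 0.250 d and 0.625 d.

The forecast, speaking of reagent ending and “leaving starting material unreacted”, gave 57.5% at 0.45 d.

The flask gave 58.4% at 0.403 d, and it ended with 38% starting material against the reckoned 38.4%.

    second substrate + reagent → second product (k = 1.51 M⁻¹ h⁻¹)
    third substrate + reagent → third product (k = 0.849 M⁻¹ h⁻¹)
    starting material + reagent → target (k = 8.29 M⁻¹ h⁻¹)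
    target ⇌ isomer of the product (K = 2.30, k = 0.00598 h⁻¹)

A neighbouring flask, like the flask but charged with 0.062 M of third substrate, ended with 82.1% of that substrate left. Raised to the power a, this gives 15.3% starting material, and the neighbouring flask held 14.7%. Its target stood highest at 76.3%.

The earlier runs and the new flask were generated by integration for substances that don't exist, noise included.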